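**Plan**

- Retrosynthesis: the five benzyl ethers are removed last. Ring C is then opened at O1–C2 and at the C3–OH bond to a 2'-hydroxychalcone, and Cα=Cβ is cut (aldol) to a methyl ketone and 4-methoxybenzaldehyde. The C8–CH2 bond of the bridge is cut (Friedel–Crafts) to 2,4,6-trihydroxyacetophenone and a ring D benzylic alcohol, and finally the aryl–acyl bond of ring D.
- Forward: 2-methylphloroglucinol is acylated, O-methylated, benzylated, formylated and reduced to the ring D benzylic alcohol. This alkylates ring A; dibenzylation, chalcone formation, oxidative closure of ring C and hydrogenolysis follow. Ring C is the only ring that is built.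
- Enabling feature: ring C holds both O1–C2 and the C3 hydroxyl, and one oxidation of Cα=Cβ can deliver both. In the chalcone the only free phenol sits on the carbon (future C8a) between the acyl-bearing carbon (C4a) and the bridge-bearing carbon (C8), so O1 can only come from it.
- Stereochemistry: the target has no stereocentre. The E-alkene of the chalcone forms under thermodynamic control, and the two transient centres of the key step are erased by dehydrogenation.

Key step: step 9

Remark: the stereocentres of the non-isolated intermediates 13, 15 and 16 are racemic and each is drawn as one enantiomer. ArD stands for the ring D group 2,4-bis(benzyloxy)-3-[3-(4-benzyloxyphenyl)propanoyl]-6-methoxy-5-methylphenyl, and ring E is the 4-oxygenated phenyl ring of the propanoyl arm.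

**Route**

Step 1
Reactants: 1 2-methylbenzene-1,3,5-triol; 2 3-(4-hydroxyphenyl)propanoic acid
Product: 3 3-(4-hydroxyphenyl)-1-(2,4,6-trihydroxy-3-methylphenyl)propan-1-one
Conditions: BF3·OEt2 (solvent and promoter), 85 °C; then aq. NaOAc
Reagents that add atoms: none
Why: Friedel–Crafts acylation of a phloroglucinol by a free carboxylic acid under BF3 activation is the standard entry to phloretin-type dihydrochalcones, and the two open ring positions of 1 are equivalent by symmetry, so only one aryl ketone can form.

Step 2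
Reactants: 3 3-(4-hydroxyphenyl)-1-(2,4,6-trihydroxy-3-methylphenyl)propan-1-one
Product: 4 1-(2,6-dihydroxy-4-methoxy-3-methylphenyl)-3-(4-hydroxyphenyl)propan-1-one
Conditions: MeI (1.05 equiv), K2CO3 (1.0 equiv), acetone, 0 °C → rt
Reagents that add atoms: iodomethane, CI
Why: Williamson O-methylation with limiting base and reagent should go to the hydroxyl para to the ketone, the most acidic phenol and the only one on that ring not hydrogen-bonded to the carbonyl, just as the 7-hydroxyl of 5,7,4'-trihydroxyflavanones is alkylated first.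

Step 3
Reactants: 4 1-(2,6-dihydroxy-4-methoxy-3-methylphenyl)-3-(4-hydroxyphenyl)propan-1-one
Product: 5 1-[2,6-bis(benzyloxy)-4-methoxy-3-methylphenyl]-3-[4-(benzyloxy)phenyl]propan-1-one
Conditions: BnBr (4 equiv), K2CO3 (5 equiv), Bu4NI (cat.), DMF, 70 °C
Reagents that add atoms: benzyl bromide, BrCc1ccccc1
Why: exhaustive Williamson benzylation in warm DMF overcomes the carbonyl chelation of the two ortho hydroxyls, as in the preparation of 2,4,6-tris(benzyloxy)aryl ketones, while K2CO3 is too weak to enolise the ketone.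

Step 4
Reactants: 5 1-[2,6-bis(benzyloxy)-4-methoxy-3-methylphenyl]-3-[4-(benzyloxy)phenyl]propan-1-one
Product: 7 2,4-bis(benzyloxy)-3-[3-(4-benzyloxyphenyl)propanoyl]-6-methoxy-5-methylbenzaldehyde (ArD-CHO), via aryl iminium chloride 6 (not isolated)
Conditions: POCl3 (1.5 equiv), DMF, 0 °C → rt; then H2O
Reagents that add atoms: N,N-dimethylformamide, CN(C)C=O; water, O
Why: Vilsmeier–Haack formylation should attack the only unsubstituted carbon of the trialkoxy ring (ortho to two ether oxygens, para to the third), because the mono-alkoxy ring E is too weakly activated and the twisted, doubly ortho-flanked ketone enolises too slowly to be haloformylated at room temperature.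

Step 5
Reactants: 7 2,4-bis(benzyloxy)-3-[3-(4-benzyloxyphenyl)propanoyl]-6-methoxy-5-methylbenzaldehyde
Product: 8 1-[2,6-bis(benzyloxy)-3-(hydroxymethyl)-4-methoxy-5-methylphenyl]-3-[4-(benzyloxy)phenyl]propan-1-one (ArD-CH2OH)
Conditions: NaBH4 (0.5 equiv), THF/MeOH, −20 °C
Reagents that add atoms: none
Why: chemoselective borohydride reduction, in which the aldehyde should be consumed at low temperature well before the ketone, whose carbonyl is shielded by two ortho benzyloxy groups.

Step 6
Reactants: 8 ArD-CH2OH; 9 1-(2,4,6-trihydroxyphenyl)ethan-1-one (3 equiv)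
Product: 10 1-[3-(ArD-methyl)-2,4,6-trihydroxyphenyl]ethan-1-one
Conditions: TsOH·H2O (0.1 equiv), 1,4-dioxane, rt, slow addition of 8
Reagents that add atoms: none
Why: acid-catalysed Friedel–Crafts benzylation, in which the 2,4,6-trialkoxybenzylic alcohol ionises readily with loss of water to a stabilised cation that has no free ring position of its own and is captured by the excess acylphloroglucinol at one of its two equivalent nucleophilic carbons, any O-alkylation being reversible under acid, as in the methylene bridging of acylphloroglucinols.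

Step 7
Reactants: 10 1-[3-(ArD-methyl)-2,4,6-trihydroxyphenyl]ethan-1-one
Product: 11 1-[4,6-bis(benzyloxy)-3-(ArD-methyl)-2-hydroxyphenyl]ethan-1-one
Conditions: BnBr (2.1 equiv), K2CO3 (2.2 equiv), acetone, reflux
Reagents that add atoms: benzyl bromide, BrCc1ccccc1
Why: chelation- and steric-controlled Williamson benzylation with two equivalents of halide should etherify the para hydroxyl and the less hindered ortho hydroxyl, leaving the hydroxyl wedged between the acetyl group and the bulky arylmethyl group hydrogen-bonded to the carbonyl, as in the usual dialkylation of 3-substituted phloracetophenones.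

Step 8
Reactants: 11 1-[4,6-bis(benzyloxy)-3-(ArD-methyl)-2-hydroxyphenyl]ethan-1-one; 12 4-methoxybenzaldehyde
Product: 14 (E)-1-[4,6-bis(benzyloxy)-3-(ArD-methyl)-2-hydroxyphenyl]-3-(4-methoxyphenyl)prop-2-en-1-one, via aldol adduct 13 (not isolated)
Conditions: KOH (50% aq.), EtOH/THF, rt
Reagents that add atoms: none
Why: Claisen–Schmidt condensation of the methyl ketone with a non-enolisable aldehyde should give the E-enone under thermodynamic control by E1cB dehydration of 13, whereas the ring D ketone carries a hindered α-methylene whose aldol adduct dehydrates with difficulty and reverts.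

Step 9
Reactants: 14 (E)-1-[4,6-bis(benzyloxy)-3-(ArD-methyl)-2-hydroxyphenyl]-3-(4-methoxyphenyl)prop-2-en-1-one
Product: 17 5,7-bis(benzyloxy)-3-hydroxy-2-(4-methoxyphenyl)-8-(ArD-methyl)-4H-chromen-4-one, via trans-chalcone epoxide 15 (not isolated), via trans-dihydroflavonol 16 (not isolated)
Conditions: 30% aq. H2O2 (5 equiv), 2 M aq. NaOH, MeOH/THF, 0 °C → rt
Reagents that add atoms: hydrogen peroxide, OO
Why: Algar–Flynn–Oyamada reaction: hydroperoxide anion adds to the enone β-carbon and the enolate displaces hydroxide to give trans-epoxide 15 (Weitz–Scheffer epoxidation), the C2' phenoxide opens the epoxide at the benzylic carbon to form O1–C2 and leave the C3 hydroxyl in trans-dihydroflavonol 16, and further alkaline peroxide dehydrogenates C2–C3 to the flavonol. The closest known case is the AFO conversion of 3'-alkyl-2'-hydroxy-4',6'-dialkoxy-4-methoxychalcones into 8-alkyl-5,7-dialkoxy-4'-methoxyflavonols. Ring C closes by a 6-endo-tet epoxide opening, in competition with the 5-exo-tet opening at the α-carbon that would lead to an aurone. The two stereocentres of 15 and 16 form racemic (trans from the E-alkene and from anti opening) and both are erased by the final dehydrogenation, so no stereocontrol is needed. The step needs attack at Cβ over Cα, which the electron-releasing 4-methoxyphenyl group favours by weakening the benzylic C–O bond and which a cold reaction mixture supports, and it needs attack by the right oxygen, which is certain because the hydroxyl between the acyl-bearing and the bridge-bearing carbon is the only free phenol. Ring D stays out of the reaction because it has no free phenol (no Dakin-type oxidation, no base-induced loss from the methylene bridge) and its ketone is saturated.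

Step 10
Reactants: 17 5,7-bis(benzyloxy)-3-hydroxy-2-(4-methoxyphenyl)-8-(ArD-methyl)-4H-chromen-4-one
Product: 18 4'''-hydroxytrianguletin
Conditions: H2 (1 atm), Pd/C (10% palladium on carbon), THF/MeOH, rt
Reagents that add atoms: none
Why: catalytic hydrogenolysis should cleave the five benzyl aryl ethers at room temperature and leave the flavonol enone, the aryl ketone, the two methyl ethers and the diarylmethane untouched.

**Compound list**

1 | 2-methylbenzene-1,3,5-triol | Cc1c(O)cc(O)cc1O | starting material
2 | 3-(4-hydroxyphenyl)propanoic acid | O=C(O)CCc1ccc(O)cc1 | starting material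
3 | 3-(4-hydroxyphenyl)-1-(2,4,6-trihydroxy-3-methylphenyl)propan-1-one | Cc1c(O)cc(O)c(C(=O)CCc2ccc(O)cc2)c1O | intermediate
4 | 1-(2,6-dihydroxy-4-methoxy-3-methylphenyl)-3-(4-hydroxyphenyl)propan-1-one | COc1cc(O)c(C(=O)CCc2ccc(O)cc2)c(O)c1C | intermediate
5 | 1-[2,6-bis(benzyloxy)-4-methoxy-3-methylphenyl]-3-[4-(benzyloxy)phenyl]propan-1-one | COc1cc(OCc2ccccc2)c(C(=O)CCc2ccc(OCc3ccccc3)cc2)c(OCc2ccccc2)c1C | intermediate
6 | N-({2,4-bis(benzyloxy)-3-[3-(4-benzyloxyphenyl)propanoyl]-6-methoxy-5-methylphenyl}methylidene)-N-methylmethanaminium chloride | C[N+](C)=Cc1c(OC)c(C)c(OCc2ccccc2)c(C(=O)CCc2ccc(OCc3ccccc3)cc2)c1OCc1ccccc1.[Cl-] | intermediate (not isolated)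
7 | 2,4-bis(benzyloxy)-3-[3-(4-benzyloxyphenyl)propanoyl]-6-methoxy-5-methylbenzaldehyde | O=Cc1c(OC)c(C)c(OCc2ccccc2)c(C(=O)CCc2ccc(OCc3ccccc3)cc2)c1OCc1ccccc1 | intermediate
8 | 1-[2,6-bis(benzyloxy)-3-(hydroxymethyl)-4-methoxy-5-methylphenyl]-3-[4-(benzyloxy)phenyl]propan-1-one | OCc1c(OC)c(C)c(OCc2ccccc2)c(C(=O)CCc2ccc(OCc3ccccc3)cc2)c1OCc1ccccc1 | intermediate
9 | 1-(2,4,6-trihydroxyphenyl)ethan-1-one | CC(=O)c1c(O)cc(O)cc1O | starting material
10 | 1-[3-({2,4-bis(benzyloxy)-3-[3-(4-benzyloxyphenyl)propanoyl]-6-methoxy-5-methylphenyl}methyl)-2,4,6-trihydroxyphenyl]ethan-1-one | CC(=O)c1c(O)cc(O)c(Cc2c(OCc3ccccc3)c(C(=O)CCc3ccc(OCc4ccccc4)cc3)c(OCc3ccccc3)c(C)c2OC)c1O | intermediate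
11 | 1-[4,6-bis(benzyloxy)-3-({2,4-bis(benzyloxy)-3-[3-(4-benzyloxyphenyl)propanoyl]-6-methoxy-5-methylphenyl}methyl)-2-hydroxyphenyl]ethan-1-one | CC(=O)c1c(OCc2ccccc2)cc(OCc2ccccc2)c(Cc2c(OCc3ccccc3)c(C(=O)CCc3ccc(OCc4ccccc4)cc3)c(OCc3ccccc3)c(C)c2OC)c1O | intermediate
12 | 4-methoxybenzaldehyde | COc1ccc(C=O)cc1 | starting material
13 | 1-[4,6-bis(benzyloxy)-3-(ArD-methyl)-2-hydroxyphenyl]-3-hydroxy-3-(4-methoxyphenyl)propan-1-one (racemic, R enantiomer drawn) | COc1ccc(cc1)[C@H](O)CC(=O)c1c(OCc2ccccc2)cc(OCc2ccccc2)c(Cc2c(OCc3ccccc3)c(C(=O)CCc3ccc(OCc4ccccc4)cc3)c(OCc3ccccc3)c(C)c2OC)c1O | intermediate (not isolated)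
14 | (E)-1-[4,6-bis(benzyloxy)-3-(ArD-methyl)-2-hydroxyphenyl]-3-(4-methoxyphenyl)prop-2-en-1-one | COc1ccc(/C=C/C(=O)c2c(OCc3ccccc3)cc(OCc3ccccc3)c(Cc3c(OCc4ccccc4)c(C(=O)CCc4ccc(OCc5ccccc5)cc4)c(OCc4ccccc4)c(C)c3OC)c2O)cc1 | intermediate
15 | [4,6-bis(benzyloxy)-3-(ArD-methyl)-2-hydroxyphenyl][trans-3-(4-methoxyphenyl)oxiran-2-yl]methanone (racemic, one enantiomer drawn) | COc1ccc(cc1)[C@H]6[C@@H](O6)C(=O)c2c(OCc3ccccc3)cc(OCc3ccccc3)c(Cc3c(OCc4ccccc4)c(C(=O)CCc4ccc(OCc5ccccc5)cc4)c(OCc4ccccc4)c(C)c3OC)c2O | intermediate (not isolated)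
16 | trans-5,7-bis(benzyloxy)-3-hydroxy-2-(4-methoxyphenyl)-8-(ArD-methyl)chroman-4-one (racemic, 2R,3R enantiomer drawn) | COc1ccc(cc1)[C@@H]2[C@@H](O)C(=O)c3c(OCc4ccccc4)cc(OCc4ccccc4)c(Cc4c(OCc5ccccc5)c(C(=O)CCc5ccc(OCc6ccccc6)cc5)c(OCc5ccccc5)c(C)c4OC)c3O2 | intermediate (not isolated)
17 | 5,7-bis(benzyloxy)-3-hydroxy-2-(4-methoxyphenyl)-8-(ArD-methyl)-4H-chromen-4-one (penta-O-benzyl 4'''-hydroxytrianguletin) | COc1ccc(cc1)-c2oc3c(Cc4c(OCc5ccccc5)c(C(=O)CCc5ccc(OCc6ccccc6)cc5)c(OCc5ccccc5)c(C)c4OC)c(OCc4ccccc4)cc(OCc4ccccc4)c3c(=O)c2O | intermediate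
18 | 4'''-hydroxytrianguletin | COc1ccc(-c2oc3c(Cc4c(O)c(C(=O)CCc5ccc(O)cc5)c(O)c(C)c4OC)c(O)cc(O)c3c(=O)c2O)cc1 | target

**Step count**

Total: 10 steps. Longest linear sequence: 10 steps (1 → 3 → 4 → 5 → 7 → 8 → 10 → 11 → 14 → 17 → 18). Compounds 2, 9 and 12 are bought and enter at steps 1, 6 and 8.

**Steps most likely to fail, with fallbacks**

Step 9. The epoxide may be opened at the α-carbon instead of the benzylic carbon, because the 6'-benzyloxy group twists the aroyl unit and favours the five-membered (aurone) closure. The fallback sets out from chalcone 14 and separates the two bond formations. Oxidative cyclisation with catalytic I2 in DMSO at about 120 °C (oxa-Michael closure of O1–C2, then dehydrogenation) should give the flavone F1. Dimethyldioxirane in acetone/CH2Cl2 at 0 °C should then epoxidise C2=C3 to the 2,3-epoxyflavanone F2. A trace of TsOH should open this to the 3-hydroxyflavone, which is compound 17, where the route is rejoined.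

Step 6. Capture of the benzylic cation by the acyl-deactivated triol 9 may be too slow. Ipso-substitution on a second molecule of 8 with loss of formaldehyde, double alkylation of 9, or acid-induced scrambling of the bridge could then take over. The fallback sets out from alcohol 8 and uses phloroglucinol itself (5 equiv, catalytic TsOH, dioxane, rt), a far stronger nucleophile with three equivalent carbons, to give the C-benzylphloroglucinol F3. Its two open positions are equivalent, so mono-C-acetylation (Ac2O, BF3·OEt2, EtOAc, 0 °C → rt, then brief K2CO3/MeOH to cleave any aryl acetate) can give only compound 10, where the route continues.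

Step 7. Regiocontrol between the two ortho hydroxyls of ring A may be lost, with benzylation of the hydroxyl next to the bridge, or a third benzyl group may be introduced. The fallback fixes the ether pattern before the rings are joined. Starting from 9, the standard chelation-controlled dibenzylation (BnBr 2.1 equiv, K2CO3, acetone, reflux; the two ortho hydroxyls are still equivalent) gives 2-hydroxy-4,6-bis(benzyloxy)acetophenone F4. This is alkylated with alcohol 8 under catalytic TsOH in MeCN/CH2Cl2. The cation should enter ortho to the free hydroxyl, the less hindered of the two open positions (the other lies between two benzyloxy groups), which gives compound 11 directly.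

**Further compounds**

F1 | step 9 | 5,7-bis(benzyloxy)-2-(4-methoxyphenyl)-8-(ArD-methyl)-4H-chromen-4-one | COc1ccc(cc1)-c2cc(=O)c3c(OCc4ccccc4)cc(OCc4ccccc4)c(Cc4c(OCc5ccccc5)c(C(=O)CCc5ccc(OCc6ccccc6)cc5)c(OCc5ccccc5)c(C)c4OC)c3o2
F2 | step 9 | 5,7-bis(benzyloxy)-2,3-epoxy-2-(4-methoxyphenyl)-8-(ArD-methyl)chroman-4-one (racemic, one enantiomer drawn) | COc1ccc(cc1)[C@]23O[C@H]2C(=O)c4c(OCc5ccccc5)cc(OCc5ccccc5)c(Cc5c(OCc6ccccc6)c(C(=O)CCc6ccc(OCc7ccccc7)cc6)c(OCc6ccccc6)c(C)c5OC)c4O3
F3 | step 6 | 2-({2,4-bis(benzyloxy)-3-[3-(4-benzyloxyphenyl)propanoyl]-6-methoxy-5-methylphenyl}methyl)benzene-1,3,5-triol | Oc1cc(O)c(Cc2c(OCc3ccccc3)c(C(=O)CCc3ccc(OCc4ccccc4)cc3)c(OCc3ccccc3)c(C)c2OC)c(O)c1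
F4 | step 7 | 1-[2,4-bis(benzyloxy)-6-hydroxyphenyl]ethan-1-one | CC(=O)c1c(O)cc(OCc2ccccc2)cc1OCc1ccccc1
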